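Late in the run this flask turns on what is left: how much nucleophile is unused, and how much of that is still free to react.

electrophile 0.25 M; nucleophile 0.225 M; solid base 0.125 M; time 8.0 min

    electrophile + nucleophile → acid set free + target (k1 = 0.643 M⁻¹ s⁻¹)
    nucleophile + acid set free ⇌ protonated nucleophile, settled at all times (K2 = 560 M⁻¹)
    acid set free + free base ⇌ salt of the base, settled at all times (K3 = 4920 M⁻¹)
    solid base ⇌ free base, rate k4*(cs4 - [free base]) while solid is left; crystals form when [free base] > cs4 (cs4 = 0.17 M, k4 = 0.0451 s⁻¹)
    target ⇌ isomer of the product (K5 = 2.13, k5 = 0.00183 s⁻¹)

- part of the electrophile that has reacted at 8.0 min
- share of the unused nucleophile that is free and not bound as protonated nucleophile, at 8.0 min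

- as a solid, counted per litre of solution: solid base
- at the start none of the solid base is in solution
- run time (flask): 8.0 min

In the first instants the coupling sets free acid at 0.0362 M s⁻¹, faster than the solid base can dissolve, at most 0.00767 M s⁻¹. So the acid lands on the nucleophile in the fast protonation, and free base takes it over as it dissolves, its constant 4920 M⁻¹ standing above 560 M⁻¹.

In the middle, the 0.125 M of solid base needs at least 16.3 s at that top rate, short against 8.0 min. From then on this reckoning counts u, the unused nucleophile, free and protonated together. Acid made equals c(nucleophile charged) minus u, the salt of the base holds about 0.125 M, and protonated nucleophile holds nearly u. So c(acid set free) = acid surplus + c(free base) − 2u, where the acid surplus, the nucleophile charge minus the base charge, is 0.100 M.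

Towards the end, the free share is 1/(1 + 560 M⁻¹·c(acid set free)). Free base set aside, this balance puts acid at zero when the electrophile reacted is 70.0%, where 2u meets the surplus. Past that point acid climbs towards 0.100 M and the free share sinks towards 1.75%. The nucleophile, the limiting reagent, caps the conversion at 90.0%. This reckoning stops at these marks.

The forecast integrated the slowed rate by hand and gave 80.8% reacted and 3.1% free, from the ground that “Acid forms faster than the base can dissolve”. Its conversion lies between the 70.0% and 90.0% of this reckoning, and its free share stands above 1.75%.

The flask gives 80.9% reacted and 3.12% free. The electrophile's half-life by the coupling has stretched from 0.080 min at the charges to 25 min at the asked time. In this flask at the asked time u is 0.0229 M, so the balance with the surplus gives acid 0.0547 M and a free share of 3.16%. In the neighbour flask with 0.21 M of solid base the surplus is 0.0150 M. At the asked time that neighbour's 0.00348 M of free base and u of 0.00342 M give acid 0.0116 M and a free share of 13.3%, and the neighbour flask itself shows 12.9%.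

The numbers of this flask are those of an exercise; the flask was simulated.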